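**Retrosynthetic overview**

1. Target 15 is reached by global hydrogenolysis of 22 benzyl ethers; the two upper interflavan bonds (C4–C8) are cut in turn, each back to the same 4β-(2-ethoxyethoxy) electrophile 3 made from (−)-epigallocatechin.
2. The lower dimer 12 is cut at two bonds of ring A of the terminal epicatechin unit at once: C4–C4a (closure of its ring C) and C8–C4 of the gallate unit. This gives the open-chain epoxy aryl ether 10 and the gallate electrophile 5 (3 plus acid 4).
3. Enabling feature: ring A of the terminal unit is a phloroglucinol triether whose two carbons ortho to O1 (C4a and C8) both carry carbon substituents in the target, while C4 is a CH2 next to the C3 carbinol. C3–O/C4 is therefore a latent terminal epoxide with C4a as its internal nucleophile, and C8 is left to take the flavan cation.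
4. Ether 10 comes from phenol 9 and erythro epoxy alcohol 8 (Mitsunobu, O1–C2 with inversion); 8 comes from aldehyde 6 by vinyl addition and Sharpless kinetic resolution, which sets C2 and C3.
5. Ring order: ring C of each of the three upper units is bought intact in epigallocatechin; ring C of the terminal unit is the only ring built (step 7); no ring is formed afterwards.

Key step: step 7

Remark on the structure: the SMILES is read as having every flavan unit 2R,3R (2,3-cis) and every interflavan bond 4β (trans to O3), with the galloyl ester on the third unit from the top.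

**Step 1**
Reactants: 1 (−)-epigallocatechin
Product: 2 5,7,3',4',5'-penta-O-benzyl-(−)-epigallocatechin (3-OH free)
Conditions: BnBr (5.5 equiv), K2CO3, DMF, 0 °C to rt, N2
Reagents that add atoms: benzyl bromide, BrCc1ccccc1
Why: Williamson etherification; K2CO3 deprotonates the five phenols but not the secondary 3-OH, so only phenolic oxygens should be benzylated, and the mild temperature should avoid base-induced epimerization at C2.

**Step 2**
Reactants: 2 5,7,3',4',5'-penta-O-benzyl-(−)-epigallocatechin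
Product: 3 (2R,3R,4S)-4β-(2-ethoxyethoxy)-5,7,3',4',5'-penta-O-benzylepigallocatechin
Conditions: DDQ (2 equiv), 2-ethoxyethanol (5 equiv), CH2Cl2, rt
Reagents that add atoms: 2-ethoxyethanol, CCOCCO
Why: DDQ benzylic oxidation (hydride abstraction at C4, activated by the ring A oxygens) should give a cation that the alcohol traps on the face anti to the C2 aryl group and the 3-OH, setting the 4β acetal; this is the standard C4 activation of benzylated flavan-3-ols.

**Step 3**
Reactants: 3 (2R,3R,4S)-4β-(2-ethoxyethoxy)-5,7,3',4',5'-penta-O-benzylepigallocatechin; 4 3,4,5-tris(benzyloxy)benzoic acid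
Product: 5 4β-(2-ethoxyethoxy)-5,7,3',4',5'-penta-O-benzylepigallocatechin 3-O-[3,4,5-tris(benzyloxy)benzoate]
Conditions: DCC (1.5 equiv), DMAP (0.2 equiv), CH2Cl2, rt
Reagents that add atoms: none
Why: Steglich esterification of the axial 3-OH; the conditions are non-acidic, so the C4 acetal should survive, and no stereocenter is touched.

**Step 4**
Reactants: 6 3,4-bis(benzyloxy)benzaldehyde
Product: 7 rac-1-[3,4-bis(benzyloxy)phenyl]prop-2-en-1-ol
Conditions: vinylmagnesium bromide, THF, −78 to 0 °C; aqueous work-up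
Reagents that add atoms: vinylmagnesium bromide, C=C[Mg]Br
Why: Grignard 1,2-addition to the aldehyde; no stereocontrol is needed because the racemate is resolved in the next step.

**Step 5**
Reactants: 7 rac-1-[3,4-bis(benzyloxy)phenyl]prop-2-en-1-ol
Product: 8 (S)-[3,4-bis(benzyloxy)phenyl][(R)-oxiran-2-yl]methanol (erythro epoxy alcohol)
Conditions: Ti(OiPr)4 (0.2 equiv), diisopropyl L-(+)-tartrate (0.3 equiv), t-BuOOH (0.6 equiv), 4 Å molecular sieves, CH2Cl2, −20 °C
Reagents that add atoms: tert-butyl hydroperoxide, CC(C)(C)OO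
Why: Sharpless kinetic resolution (Katsuki–Sharpless epoxidation of a secondary allylic alcohol); with the L-(+)-tartrate the (R)-alcohol should be epoxidized much faster than the (S)-alcohol and give the erythro product, so the catalyst fixes both future flavan stereocenters (C2 as the (S)-carbinol, C3 as the (R)-oxirane carbon) in one event.

**Step 6**
Reactants: 8 (S)-[3,4-bis(benzyloxy)phenyl][(R)-oxiran-2-yl]methanol; 9 3,5-bis(benzyloxy)phenol
Product: 10 (R)-2-{(R)-[3,4-bis(benzyloxy)phenyl][3,5-bis(benzyloxy)phenoxy]methyl}oxirane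
Conditions: PPh3, DIAD, toluene, 0 °C to rt
Reagents that add atoms: none
Why: Mitsunobu etherification with SN2 inversion at the benzylic carbinol should turn the erythro alcohol into the threo aryl ether that maps onto the 2,3-cis flavan; toluene and low temperature disfavour an ion-pair path, and the epoxide is inert under these neutral conditions.

**Step 7**
Reactants: 10 (R)-2-{(R)-[3,4-bis(benzyloxy)phenyl][3,5-bis(benzyloxy)phenoxy]methyl}oxirane (2.5 equiv); 5 4β-(2-ethoxyethoxy)-5,7,3',4',5'-penta-O-benzylepigallocatechin 3-O-[3,4,5-tris(benzyloxy)benzoate]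
Product: 12 protected dimer [5,7,3',4',5',3'',4'',5''-octa-O-benzyl-(−)-epigallocatechin 3-O-gallate]-(4β→8)-[5,7,3',4'-tetra-O-benzyl-(−)-epicatechin], via tetra-O-benzylepicatechin 11 (not isolated)
Conditions: BF3·OEt2 (0.2 equiv), CH2Cl2, −78 to −40 °C; then 5, TMSOTf (0.1 equiv), −78 to −30 °C; Et3N quench
Reagents that add atoms: none
Why: BF3 coordinates the terminal epoxide of 10 and the phloroglucinol-type ring attacks its primary carbon (future C4) through the carbon ortho to the ether oxygen (future C4a), rearomatization giving 11; TMSOTf then ionizes the C4 acetal of 5 to the ring-A-stabilized benzylic cation (bridged on its α face by the 3-O-galloyl carbonyl), which is captured by C8 of 11 with loss of a proton. The closest known reaction types are the Lewis-acid-catalysed cyclialkylation of aryl glycidyl ethers to chroman-3-ols and the TMSOTf-catalysed condensation of 4-alkoxyflavans with benzylated flavan-3-ols. Ring C closes in the 6-endo mode (attack at the distal CH2 of the epoxide, C3–O bond kept), the 5-exo alternative at the internal carbon being disfavoured by the neighbouring aryl-bearing C2 and by the strain of a dihydrobenzofuran-forming transition state. The closure creates no stereocenter and breaks no bond to C2 or C3, so (2R,3R) is carried over from 10; the one new stereocenter, C4 of the gallate unit, should be set 4β (trans to O3) by substrate control, the nucleophile adding anti to the axial 3-acyloxy group and its bridging acyloxonium. Two selectivities are needed: endo over exo opening, secured by the unhindered primary terminus, and C8 over C6 in the coupling, secured by closing the ring first so that the nucleophile is a flavan whose C8 (ortho to O1, para to O5) is the established preferred site, with the excess of 10 outcompeting the ring A carbons of 5. Catalytic acid at low temperature should keep the ionizable benzylic C2–O1 ether of 10 and 11 intact.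

**Step 8**
Reactants: 12 protected dimer (2 equiv); 3 (2R,3R,4S)-4β-(2-ethoxyethoxy)-5,7,3',4',5'-penta-O-benzylepigallocatechin (added slowly)
Product: 13 protected trimer [penta-O-benzyl-(−)-epigallocatechin]-(4β→8)-[octa-O-benzyl-(−)-epigallocatechin 3-O-gallate]-(4β→8)-[tetra-O-benzyl-(−)-epicatechin]
Conditions: TMSOTf (0.1 equiv), CH2Cl2, −78 °C; Et3N quench
Reagents that add atoms: none
Why: Lewis-acid-catalysed Friedel–Crafts flavan condensation; the cation from 3 should be attacked on its β face (anti to the axial 3-OH and the C2 aryl group, giving 4β) by C8 of the gallate unit of 12, the only free ring A carbon ortho to a ring oxygen O1, while excess 12 and slow addition suppress self-condensation of 3.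

**Step 9**
Reactants: 13 protected trimer (1.5 equiv); 3 (2R,3R,4S)-4β-(2-ethoxyethoxy)-5,7,3',4',5'-penta-O-benzylepigallocatechin (added slowly)
Product: 14 protected tetramer (22 benzyl ethers)
Conditions: TMSOTf (0.1 equiv), CH2Cl2, −78 °C; Et3N quench
Reagents that add atoms: none
Why: the same Friedel–Crafts flavan condensation; C8 of the newly added top unit of 13 is again the only free position ortho to a ring oxygen O1 and should react, with 4β selectivity set by the 3-OH and C2 aryl group of the electrophile.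

**Step 10**
Reactants: 14 protected tetramer
Product: 15 target tetramer
Conditions: H2 (1 atm), Pd(OH)2/C, THF–MeOH–H2O, rt; filtration, Sephadex LH-20, lyophilization
Reagents that add atoms: none
Why: catalytic hydrogenolysis should cleave all 22 benzyl ethers under neutral conditions that leave the aryl gallate ester, the interflavan bonds, the cyclic benzylic ethers and every stereocenter untouched.

**Compound list**

1 | (−)-epigallocatechin | O[C@@H]1Cc2c(O)cc(O)cc2O[C@@H]1c1cc(O)c(O)c(O)c1 | starting material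
2 | 5,7,3',4',5'-penta-O-benzyl-(−)-epigallocatechin | O[C@@H]1Cc2c(OCc3ccccc3)cc(OCc3ccccc3)cc2O[C@@H]1c1cc(OCc2ccccc2)c(OCc2ccccc2)c(OCc2ccccc2)c1 | intermediate
3 | (2R,3R,4S)-4β-(2-ethoxyethoxy)-5,7,3',4',5'-penta-O-benzylepigallocatechin | O[C@@H]1[C@@H](OCCOCC)c2c(OCc3ccccc3)cc(OCc3ccccc3)cc2O[C@@H]1c1cc(OCc2ccccc2)c(OCc2ccccc2)c(OCc2ccccc2)c1 | intermediate
4 | 3,4,5-tris(benzyloxy)benzoic acid | OC(=O)c1cc(OCc2ccccc2)c(OCc2ccccc2)c(OCc2ccccc2)c1 | starting material
5 | 4β-(2-ethoxyethoxy)-5,7,3',4',5'-penta-O-benzylepigallocatechin 3-O-[3,4,5-tris(benzyloxy)benzoate] | O=C(O[C@@H]1[C@@H](OCCOCC)c2c(OCc3ccccc3)cc(OCc3ccccc3)cc2O[C@@H]1c1cc(OCc2ccccc2)c(OCc2ccccc2)c(OCc2ccccc2)c1)c1cc(OCc2ccccc2)c(OCc2ccccc2)c(OCc2ccccc2)c1 | intermediate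
6 | 3,4-bis(benzyloxy)benzaldehyde | O=Cc1ccc(OCc2ccccc2)c(OCc2ccccc2)c1 | starting material
7 | rac-1-[3,4-bis(benzyloxy)phenyl]prop-2-en-1-ol | OC(C=C)c1ccc(OCc2ccccc2)c(OCc2ccccc2)c1 | intermediate
8 | (S)-[3,4-bis(benzyloxy)phenyl][(R)-oxiran-2-yl]methanol | O[C@@H](c1ccc(OCc2ccccc2)c(OCc2ccccc2)c1)[C@H]1CO1 | intermediate
9 | 3,5-bis(benzyloxy)phenol | Oc1cc(OCc2ccccc2)cc(OCc2ccccc2)c1 | starting material
10 | (R)-2-{(R)-[3,4-bis(benzyloxy)phenyl][3,5-bis(benzyloxy)phenoxy]methyl}oxirane | c1ccccc1COc1cc(OCc2ccccc2)cc(O[C@H](c2ccc(OCc3ccccc3)c(OCc3ccccc3)c2)[C@H]2CO2)c1 | intermediate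
11 | 5,7,3',4'-tetra-O-benzyl-(−)-epicatechin (formed in the flask in step 7) | O[C@@H]1Cc2c(OCc3ccccc3)cc(OCc3ccccc3)cc2O[C@@H]1c1ccc(OCc2ccccc2)c(OCc2ccccc2)c1 | intermediate
12 | protected dimer, [octa-O-benzyl-(−)-epigallocatechin 3-O-gallate]-(4β→8)-[tetra-O-benzyl-(−)-epicatechin] | O=C(O[C@@H]1[C@@H](c2c(OCc7ccccc7)cc(OCc7ccccc7)c3c2O[C@H](c2ccc(OCc7ccccc7)c(OCc7ccccc7)c2)[C@H](O)C3)c2c(OCc7ccccc7)cc(OCc7ccccc7)cc2O[C@@H]1c1cc(OCc7ccccc7)c(OCc7ccccc7)c(OCc7ccccc7)c1)c1cc(OCc7ccccc7)c(OCc7ccccc7)c(OCc7ccccc7)c1 | intermediate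
13 | protected trimer, [penta-O-benzyl-(−)-epigallocatechin]-(4β→8)-[octa-O-benzyl-(−)-epigallocatechin 3-O-gallate]-(4β→8)-[tetra-O-benzyl-(−)-epicatechin] | O=C(O[C@@H]1[C@@H](c2c(OCc7ccccc7)cc(OCc7ccccc7)c3c2O[C@H](c2ccc(OCc7ccccc7)c(OCc7ccccc7)c2)[C@H](O)C3)c2c(OCc7ccccc7)cc(OCc7ccccc7)c([C@H]3c4c(OCc7ccccc7)cc(OCc7ccccc7)cc4O[C@H](c4cc(OCc7ccccc7)c(OCc7ccccc7)c(OCc7ccccc7)c4)[C@@H]3O)c2O[C@@H]1c1cc(OCc7ccccc7)c(OCc7ccccc7)c(OCc7ccccc7)c1)c1cc(OCc7ccccc7)c(OCc7ccccc7)c(OCc7ccccc7)c1 | intermediate
14 | protected tetramer (22 benzyl ethers) | O=C(O[C@@H]1[C@@H](c2c(OCc7ccccc7)cc(OCc7ccccc7)c3c2O[C@H](c2ccc(OCc7ccccc7)c(OCc7ccccc7)c2)[C@H](O)C3)c2c(OCc7ccccc7)cc(OCc7ccccc7)c([C@H]3c4c(OCc7ccccc7)cc(OCc7ccccc7)c([C@H]5c6c(OCc7ccccc7)cc(OCc7ccccc7)cc6O[C@H](c6cc(OCc7ccccc7)c(OCc7ccccc7)c(OCc7ccccc7)c6)[C@@H]5O)c4O[C@H](c4cc(OCc7ccccc7)c(OCc7ccccc7)c(OCc7ccccc7)c4)[C@@H]3O)c2O[C@@H]1c1cc(OCc7ccccc7)c(OCc7ccccc7)c(OCc7ccccc7)c1)c1cc(OCc7ccccc7)c(OCc7ccccc7)c(OCc7ccccc7)c1 | intermediate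
15 | target | O=C(O[C@@H]1[C@@H](c2c(O)cc(O)c3c2O[C@H](c2ccc(O)c(O)c2)[C@H](O)C3)c2c(O)cc(O)c([C@H]3c4c(O)cc(O)c([C@H]5c6c(O)cc(O)cc6O[C@H](c6cc(O)c(O)c(O)c6)[C@@H]5O)c4O[C@H](c4cc(O)c(O)c(O)c4)[C@@H]3O)c2O[C@@H]1c1cc(O)c(O)c(O)c1)c1cc(O)c(O)c(O)c1 | target

**Count and risks**

Total step count: 10. Longest linear sequence: 7 steps (1, 2, 3, 7, 8, 9, 10 from epigallocatechin; equally 4, 5, 6, 7, 8, 9, 10 from aldehyde 6).

Steps most likely to fail:

1. Step 7. The activated epoxide may open at its internal carbon or rearrange by a hydride shift before the ring carbon reaches it, or the benzylic C2–O1 ether may ionize and erode C2. Fallback: the same C4–C4a bond is closed with reversed polarity and the coupling is run as a separate step. It sets out from 9 and 8. Ortho-iodination of 9 (N-iodosuccinimide, CH2Cl2, −78 to 0 °C) should give 2-iodo-3,5-bis(benzyloxy)phenol F1. Mitsunobu etherification of 8 with F1 (PPh3, DIAD, toluene) should give the iodo epoxy ether (R)-2-{(R)-[3,4-bis(benzyloxy)phenyl][3,5-bis(benzyloxy)-2-iodophenoxy]methyl}oxirane F2. Iodine–lithium exchange (n-BuLi, THF, −78 °C) followed by BF3·OEt2 should let the aryllithium open the epoxide at its primary carbon (anionic 6-endo closure) to give 11, now isolated. Condensation of 11 with 5 (TMSOTf, CH2Cl2, −78 °C) then returns to the route at 12.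

2. Step 9. Self-condensation of electrophile 3 through its own unsubstituted C8, and attack at the hindered C6 positions of the large trimer, may compete with the wanted C8 attack. Fallback: a bromine-capped electrophile that cannot act as a nucleophile, used in equimolar amount. It sets out from 2 and 13. Bromination of 2 (N-bromosuccinimide, CH2Cl2, −78 to 0 °C) should give 8-bromo-5,7,3',4',5'-penta-O-benzyl-(−)-epigallocatechin F3. DDQ oxidation in the presence of 2-ethoxyethanol should give 8-bromo-4β-(2-ethoxyethoxy)-5,7,3',4',5'-penta-O-benzylepigallocatechin F4. Condensation of F4 with 13 (1:1, TMSOTf, CH2Cl2, −78 °C) should give the 8-bromo protected tetramer F5. Hydrogenolysis (H2, Pd(OH)2/C, Et3N, THF–MeOH) should remove the bromine together with the benzyl groups and returns to the route at 15.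

3. Step 5. The monosubstituted alkene may be epoxidized slowly, the two enantiomers may be discriminated incompletely, and the electron-rich benzylic epoxy alcohol may be opened on the titanium centre. Fallback: enzymatic resolution followed by hydroxyl-directed epoxidation. It sets out from 7. Acylation with vinyl acetate over immobilized Candida antarctica lipase B (toluene, rt) should convert only the (R)-alcohol into (R)-1-[3,4-bis(benzyloxy)phenyl]prop-2-en-1-yl acetate F6. Methanolysis (K2CO3, MeOH) should give (R)-1-[3,4-bis(benzyloxy)phenyl]prop-2-en-1-ol F7. Epoxidation of F7 with VO(acac)2 (cat.) and t-BuOOH (CH2Cl2, 0 °C) should favour the erythro isomer and, after chromatographic removal of the threo isomer, returns to the route at 8.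

**Further compounds**

F1 | step 7 | 2-iodo-3,5-bis(benzyloxy)phenol | Oc1cc(OCc2ccccc2)cc(OCc2ccccc2)c1I
F2 | step 7 | (R)-2-{(R)-[3,4-bis(benzyloxy)phenyl][3,5-bis(benzyloxy)-2-iodophenoxy]methyl}oxirane | Ic1c(OCc2ccccc2)cc(OCc2ccccc2)cc1O[C@H](c1ccc(OCc2ccccc2)c(OCc2ccccc2)c1)[C@H]1CO1
F3 | step 9 | 8-bromo-5,7,3',4',5'-penta-O-benzyl-(−)-epigallocatechin | O[C@@H]1Cc2c(OCc3ccccc3)cc(OCc3ccccc3)c(Br)c2O[C@@H]1c1cc(OCc2ccccc2)c(OCc2ccccc2)c(OCc2ccccc2)c1
F4 | step 9 | 8-bromo-4β-(2-ethoxyethoxy)-5,7,3',4',5'-penta-O-benzylepigallocatechin | O[C@@H]1[C@@H](OCCOCC)c2c(OCc3ccccc3)cc(OCc3ccccc3)c(Br)c2O[C@@H]1c1cc(OCc2ccccc2)c(OCc2ccccc2)c(OCc2ccccc2)c1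
F5 | step 9 | 8-bromo protected tetramer (bromine on C8 of the top unit of 14) | O=C(O[C@@H]1[C@@H](c2c(OCc7ccccc7)cc(OCc7ccccc7)c3c2O[C@H](c2ccc(OCc7ccccc7)c(OCc7ccccc7)c2)[C@H](O)C3)c2c(OCc7ccccc7)cc(OCc7ccccc7)c([C@H]3c4c(OCc7ccccc7)cc(OCc7ccccc7)c([C@H]5c6c(OCc7ccccc7)cc(OCc7ccccc7)c(Br)c6O[C@H](c6cc(OCc7ccccc7)c(OCc7ccccc7)c(OCc7ccccc7)c6)[C@@H]5O)c4O[C@H](c4cc(OCc7ccccc7)c(OCc7ccccc7)c(OCc7ccccc7)c4)[C@@H]3O)c2O[C@@H]1c1cc(OCc7ccccc7)c(OCc7ccccc7)c(OCc7ccccc7)c1)c1cc(OCc7ccccc7)c(OCc7ccccc7)c(OCc7ccccc7)c1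
F6 | step 5 | (R)-1-[3,4-bis(benzyloxy)phenyl]prop-2-en-1-yl acetate | CC(=O)O[C@@H](c1ccc(OCc2ccccc2)c(OCc2ccccc2)c1)C=C
F7 | step 5 | (R)-1-[3,4-bis(benzyloxy)phenyl]prop-2-en-1-ol | O[C@@H](c1ccc(OCc2ccccc2)c(OCc2ccccc2)c1)C=C
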